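**Retrosynthetic overview**

1. Feature: ring B of the target carries three oxygen substituents in a row, the aryloxy group at C1', the hydroxyl at C2' and the methoxy group at C3' (chain at C5'). This is the pattern left when a nucleophile and then an electrophile add across the C1'–C2' triple bond of a 3-methoxyaryne.
2. Last disconnection: O–Si of the side chain (13 → 14).
3. Key disconnection: the diaryl ether bond O–C1' and the C2'–OH bond, made in one pot from fluoroarene 5, the phenoxide of ring A (from 6) and B(OMe)3/H2O2.
4. First disconnection: the C5'–CH2 bond of 5, by B-alkyl Suzuki–Miyaura coupling of bromide 3 with the 9-BBN adduct of allyl silyl ether 1.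
5. No ring is formed: both benzene rings are bought, and the target has no stereocentre.

Key step: step 2

Assumption: ring B is numbered C1' (aryloxy), C2' (hydroxyl), C3' (methoxy), C5' (hydroxypropyl chain); 2,6-dimethoxy-4-propylphenol (6) is taken as a purchased flavour compound.

**Route**

Step 1
Reactants: 1 tert-butyl(dimethyl)(prop-2-en-1-yloxy)silane; 2 9-borabicyclo[3.3.1]nonane (9-BBN); 3 1-bromo-3-fluoro-5-methoxybenzene
Product: 5 tert-butyl[3-(3-fluoro-5-methoxyphenyl)propoxy]dimethylsilane, via 9-[3-(tert-butyldimethylsilyloxy)propyl]-9-borabicyclo[3.3.1]nonane 4 (not isolated)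
Conditions: 1, 2 (0.5 M in THF), 0 °C → rt; then 3, PdCl2(dppf) (3 mol%), K3PO4 (3 M aq), DMF, 60 °C
Reagents that add atoms: none
Why: Anti-Markovnikov hydroboration of the terminal alkene by 9-BBN puts boron on the end carbon, and B-alkyl Suzuki–Miyaura coupling of borane 4 with the aryl bromide under zerovalent palladium catalysis should join that sp3 carbon to the ring while the C–F bond, the methoxy group and the silyl ether stay untouched.

Step 2
Reactants: 5 tert-butyl[3-(3-fluoro-5-methoxyphenyl)propoxy]dimethylsilane; 6 2,6-dimethoxy-4-propylphenol; 7 trimethyl borate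
Product: 13 4-[3-(tert-butyldimethylsilyloxy)propyl]-2-(2,6-dimethoxy-4-propylphenoxy)-6-methoxyphenol, via lithium 2,6-dimethoxy-4-propylphenoxide 8 (not isolated), via {4-[3-(tert-butyldimethylsilyloxy)propyl]-2-fluoro-6-methoxyphenyl}lithium 9 (not isolated), via 5-[3-(tert-butyldimethylsilyloxy)propyl]-3-methoxybenzyne 10 (not isolated), via {4-[3-(tert-butyldimethylsilyloxy)propyl]-2-(2,6-dimethoxy-4-propylphenoxy)-6-methoxyphenyl}lithium 11 (not isolated), via lithium aryl(trimethoxy)borate 12 (not isolated)
Conditions: 6 (3 equiv), n-BuLi (3 equiv), THF, −78 → −20 °C; separately 5, s-BuLi (1.0 equiv), THF, −78 °C, 1 h, then slow cannula transfer into the phenoxide at −20 °C, then 0 °C; 7 (6 equiv), −78 °C → rt; 30% H2O2, AcOH, 0 °C → rt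
Reagents that add atoms: hydrogen peroxide, OO
Why: Proposed new method: s-BuLi removes the ring hydrogen of 5 that lies between F and OMe, the most acidic one, and aryllithium 9 keeps its fluoride at −78 °C but loses LiF as soon as it meets the phenoxide solution at −20 °C, so that aryne 10 forms at a low stationary concentration of 9 inside a threefold excess of 8. The methoxy group at C3' distorts and polarises the triple bond by induction so that the remote carbon C1' is the flatter, electrophilic one, and the phenoxide oxygen adds there, its own ortho and para carbons being substituted so that only O-arylation leads to an aromatic product. This leaves aryllithium 11 with lithium at C2' between two oxygen atoms, which B(OMe)3 captures as borate 12 before acidic hydrogen peroxide moves the aryl group from boron to oxygen and so installs the C2' hydroxyl. The closest known reaction types are the addition of lithium or magnesium amides, thiolates and aryl nucleophiles to arynes made from ortho-metalated haloarenes with electrophilic capture of the new aryl metal, the O-arylation of phenols by 3-methoxybenzyne from silylaryl triflates, and lithiation–borylation–oxidation of 1,3-dioxygenated arenes, but a phenoxide has not been shown as the nucleophile of such a nucleophile-then-electrophile sequence. No ring is closed and no stereocentre is formed. The step needs O–C1' in place of O–C2' bond formation, which the C3' methoxy group secures, and it needs the phenoxide to outrun aryllithiums 9 and 11 at the aryne and the C2' lithium to find no proton, for which the excess of 8, the slow inverse addition and the preparation of 8 with n-BuLi (butane as the only by-product) are chosen.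

Step 3
Reactants: 13 4-[3-(tert-butyldimethylsilyloxy)propyl]-2-(2,6-dimethoxy-4-propylphenoxy)-6-methoxyphenol
Product: 14 4-(3-hydroxypropyl)-2-(2,6-dimethoxy-4-propylphenoxy)-6-methoxyphenol
Conditions: Bu4NF, AcOH, THF, 0 °C → rt
Reagents that add atoms: none
Why: Fluoride-mediated desilylation, driven by the strong Si–F bond, should cleave the primary silyl ether, while acetic acid keeps the electron-rich phenol from standing as its air-sensitive phenoxide and the diaryl ether and methyl ethers are inert.

**Compound list**

1 | tert-butyl(dimethyl)(prop-2-en-1-yloxy)silane | C=CCO[Si](C)(C)C(C)(C)C | starting material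
2 | 9-borabicyclo[3.3.1]nonane (9-BBN, handled as its dimer) | B1C2CCCC1CCC2 | starting material
3 | 1-bromo-3-fluoro-5-methoxybenzene | COc1cc(F)cc(Br)c1 | starting material
4 | 9-[3-(tert-butyldimethylsilyloxy)propyl]-9-borabicyclo[3.3.1]nonane (not isolated) | CC(C)(C)[Si](C)(C)OCCCB1C2CCCC1CCC2 | intermediate
5 | tert-butyl[3-(3-fluoro-5-methoxyphenyl)propoxy]dimethylsilane | COc1cc(F)cc(CCCO[Si](C)(C)C(C)(C)C)c1 | intermediate
6 | 2,6-dimethoxy-4-propylphenol | CCCc1cc(OC)c(O)c(OC)c1 | starting material
7 | trimethyl borate | COB(OC)OC | starting material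
8 | lithium 2,6-dimethoxy-4-propylphenoxide (not isolated) | [Li+].CCCc1cc(OC)c([O-])c(OC)c1 | intermediate
9 | {4-[3-(tert-butyldimethylsilyloxy)propyl]-2-fluoro-6-methoxyphenyl}lithium (not isolated) | [Li]c1c(F)cc(CCCO[Si](C)(C)C(C)(C)C)cc1OC | intermediate
10 | 5-[3-(tert-butyldimethylsilyloxy)propyl]-3-methoxybenzyne (not isolated) | COC1=CC(CCCO[Si](C)(C)C(C)(C)C)=CC#C1 | intermediate
11 | {4-[3-(tert-butyldimethylsilyloxy)propyl]-2-(2,6-dimethoxy-4-propylphenoxy)-6-methoxyphenyl}lithium (not isolated) | CCCc1cc(OC)c(Oc2cc(CCCO[Si](C)(C)C(C)(C)C)cc(OC)c2[Li])c(OC)c1 | intermediate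
12 | lithium {4-[3-(tert-butyldimethylsilyloxy)propyl]-2-(2,6-dimethoxy-4-propylphenoxy)-6-methoxyphenyl}trimethoxyborate (not isolated) | [Li+].CCCc1cc(OC)c(Oc2cc(CCCO[Si](C)(C)C(C)(C)C)cc(OC)c2[B-](OC)(OC)OC)c(OC)c1 | intermediate
13 | 4-[3-(tert-butyldimethylsilyloxy)propyl]-2-(2,6-dimethoxy-4-propylphenoxy)-6-methoxyphenol | CCCc1cc(OC)c(Oc2cc(CCCO[Si](C)(C)C(C)(C)C)cc(OC)c2O)c(OC)c1 | intermediate
14 | 4-(3-hydroxypropyl)-2-(2,6-dimethoxy-4-propylphenoxy)-6-methoxyphenol | CCCc1cc(OC)c(Oc2cc(CCCO)cc(OC)c2O)c(OC)c1 | target

**Step count**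

Total: 3 steps. Longest linear sequence: 3 steps (1 and 3 → 5 → 13 → 14).

**Steps most likely to fail**

1. Step 2 (proposed new method). The aggregated lithium phenoxide may add to the aryne too slowly, so that aryllithiums 9 and 11 capture it instead and aryl–aryl coupling and oligomerisation take over. Proton transfer to C2' before borate capture would further leave the diaryl ether without its hydroxyl.
Fallback, known chemistry only: it sets out from phenol 6 (using borane 4 of step 1) and comes back to the route at aryllithium 11. Borane 4 is coupled with an excess of purchased 3,5-dibromoanisole (PdCl2(dppf), K3PO4, DMF/H2O, 60 °C) to give tert-butyl[3-(3-bromo-5-methoxyphenyl)propoxy]dimethylsilane F1. Ullmann-type etherification of 6 with F1 (CuI, picolinic acid, K3PO4, DMSO, 90 °C), a coupling established for 2,6-disubstituted phenols with unhindered aryl bromides, gives tert-butyl{3-[3-(2,6-dimethoxy-4-propylphenoxy)-5-methoxyphenyl]propoxy}dimethylsilane F2. Directed ortho-lithiation of F2 at C2', between the two oxygens of ring B (n-BuLi, THF, 0 °C), gives 11, which is borylated with 7 and oxidised to 13 as in step 2.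

2. Step 1. Slow transmetalation of the alkylborane may let β-hydride elimination and protodeboronation compete, giving reduced arene and alkene isomers in place of the sp3–sp2 bond.
Fallback: it sets out from bromide 3 and comes back at 5. Sonogashira coupling of 3 with purchased tert-butyldimethyl(prop-2-yn-1-yloxy)silane (PdCl2(PPh3)2, CuI, Et3N, 70 °C) gives tert-butyl{[3-(3-fluoro-5-methoxyphenyl)prop-2-yn-1-yl]oxy}dimethylsilane F3, and hydrogenation of the triple bond (H2, Pd/C, EtOAc) gives 5.

3. Step 3. Under fluoride the electron-rich phenol may be partly held as its phenoxide and oxidised by air, and the polar product may be hard to free from ammonium salts.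
Fallback: the chain oxygen is carried as a benzyl ether and released by hydrogenolysis; it sets out from bromide 3 and comes back at target 14.
- Allyl benzyl ether is hydroborated with 2 to 9-[3-(benzyloxy)propyl]-9-borabicyclo[3.3.1]nonane F4 and coupled with 3 as in step 1 to give 1-[3-(benzyloxy)propyl]-3-fluoro-5-methoxybenzene F5.
- The sequence of step 2 is then run on F5: lithiation to {4-[3-(benzyloxy)propyl]-2-fluoro-6-methoxyphenyl}lithium F6, loss of LiF to 5-[3-(benzyloxy)propyl]-3-methoxybenzyne F7, addition of 8 to {4-[3-(benzyloxy)propyl]-2-(2,6-dimethoxy-4-propylphenoxy)-6-methoxyphenyl}lithium F8, capture by 7 as lithium {4-[3-(benzyloxy)propyl]-2-(2,6-dimethoxy-4-propylphenoxy)-6-methoxyphenyl}trimethoxyborate F9, and peroxide oxidation to 4-[3-(benzyloxy)propyl]-2-(2,6-dimethoxy-4-propylphenoxy)-6-methoxyphenol F10.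
- Hydrogenolysis of F10 (H2, Pd/C, EtOAc/EtOH) should free 14 under neutral conditions.

**Further compounds**

F1 | step 2 | tert-butyl[3-(3-bromo-5-methoxyphenyl)propoxy]dimethylsilane | COc1cc(Br)cc(CCCO[Si](C)(C)C(C)(C)C)c1
F2 | step 2 | tert-butyl{3-[3-(2,6-dimethoxy-4-propylphenoxy)-5-methoxyphenyl]propoxy}dimethylsilane | CCCc1cc(OC)c(Oc2cc(CCCO[Si](C)(C)C(C)(C)C)cc(OC)c2)c(OC)c1
F3 | step 1 | tert-butyl{[3-(3-fluoro-5-methoxyphenyl)prop-2-yn-1-yl]oxy}dimethylsilane | COc1cc(F)cc(C#CCO[Si](C)(C)C(C)(C)C)c1
F4 | step 3 | 9-[3-(benzyloxy)propyl]-9-borabicyclo[3.3.1]nonane | C(OCCCB1C2CCCC1CCC2)c1ccccc1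
F5 | step 3 | 1-[3-(benzyloxy)propyl]-3-fluoro-5-methoxybenzene | COc1cc(F)cc(CCCOCc2ccccc2)c1
F6 | step 3 | {4-[3-(benzyloxy)propyl]-2-fluoro-6-methoxyphenyl}lithium | [Li]c1c(F)cc(CCCOCc2ccccc2)cc1OC
F7 | step 3 | 5-[3-(benzyloxy)propyl]-3-methoxybenzyne | COC1=CC(CCCOCc2ccccc2)=CC#C1
F8 | step 3 | {4-[3-(benzyloxy)propyl]-2-(2,6-dimethoxy-4-propylphenoxy)-6-methoxyphenyl}lithium | CCCc1cc(OC)c(Oc2cc(CCCOCc3ccccc3)cc(OC)c2[Li])c(OC)c1
F9 | step 3 | lithium {4-[3-(benzyloxy)propyl]-2-(2,6-dimethoxy-4-propylphenoxy)-6-methoxyphenyl}trimethoxyborate | [Li+].CCCc1cc(OC)c(Oc2cc(CCCOCc3ccccc3)cc(OC)c2[B-](OC)(OC)OC)c(OC)c1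
F10 | step 3 | 4-[3-(benzyloxy)propyl]-2-(2,6-dimethoxy-4-propylphenoxy)-6-methoxyphenol | CCCc1cc(OC)c(Oc2cc(CCCOCc3ccccc3)cc(OC)c2O)c(OC)c1
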